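All runs are calculated with constants of no real substance; noise was put on by code.

**Amounts first.** Substrate is the smaller charge in every flask, so it is the limiting reagent. The balance is short: the percentage asked for is the product made, in mM, over the substrate charged, and that charge caps it.

| flask | substrate | reagent | initiator | remark | time |
|---|---|---|---|---|---|
| south-west | 22 mM | 40 mM | 1.3 mM | run made earlier |  |
| birch | 10 mM | 40.0 mM | 0.80 mM |  | 10 h |
| ash | 20 mM | 150 mM | 2.0 mM |  | 10 h |
| elm | 20 mM | 40.0 mM | 1.3 mM |  | 10 h |
| oak | 20 mM | 40.0 mM | 4.0 mM |  | 10 h |
| maple | 5.0 mM | 12.0 mM | 0.60 mM |  | 10 h |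

south-west run (percent of the substrate charged)

| time / min | product / % |
|---|---|
| 15.0 | 0.8 |
| 30.0 | 0.9 |
| 50.0 | 1.6 |
| 60.0 | 2.9 |
| 80.0 | 3.5 |
| 90.0 | 3.4 |
| 120 | 4.6 |

(scatter of a reading: 0.3 percentage points)

- the analysis behind the earlier runs scatters by 0.3 percentage points, standard deviation
- no earlier run changes the charge of initiator; that part of a forecast is a guess

- the flasks put in order of amount of product, in percent of the substrate charged, best first, at 10 h (birch / ash / elm / oak / maple)
- the amount of product, in percent of the substrate charged of the flask you put first, at 10 h
- the amount of product, in percent of the substrate charged of the flask you put last, at 10 h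

**What matters.** The last south-west reading carries a scatter of 6.52% of itself. The steps away from the south-west run are larger: a factor of 4.40 in substrate for maple, 3.75 in reagent for ash, 3.08 in initiator for oak, and 5.00 in time. The run tests none of these, so the reading is good enough and the dependences are the weak part.

**The number.** The south-west run made 4.6% of 22 mM in 120 min, which gives 0.506 mM h⁻¹. This is the hourly make: product formed per hour, in mM and not in percent. The reckoning here takes it as free of the substrate charge, a choice the run cannot test, and scales it with reagent and the square root of initiator. That gives 44.4% for oak, 39.7% for birch, 25.3% for elm and 20.6% for maple. For ash it gives 23.5 mM, above the 20 mM charged, so the balance cuts ash to its charge. The order reckoned is ash, oak, birch, elm, maple.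

**The forecast.** It gives ash > oak > elm > birch > maple, with 60% for the first flask and 4.5% for the last, and elm at about 20 % over birch at about 17 %. It differs from the reckoning above in taking the rate as first order in substrate. Its grounds: “One run cannot reveal any orders, so these are assumptions”.

**The flask.**

    first chain carrier → ended carrier (k = 7680 h⁻¹)
    substrate + second chain carrier → by-product + first chain carrier (k = 9.84 × 10⁶ M⁻¹ h⁻¹)
    reagent ⇌ dormant form (K = 5.90, k = 0.261 h⁻¹)
    reagent + first chain carrier → product + second chain carrier (k = 7.30 × 10⁶ M⁻¹ h⁻¹)
    substrate + initiating radical → capped initiator + first chain carrier (k = 92000 M⁻¹ s⁻¹)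
    initiator → 2 initiating radical (k = 0.00699 h⁻¹)
    2 second chain carrier → ended chains A (k = 6.60 × 10⁶ M⁻¹ s⁻¹)
    2 first chain carrier → ended chains B (k = 3.00 × 10⁷ M⁻¹ s⁻¹)

The flasks give ash > oak > birch > elm > maple, with 57.4% in ash, 7.25% in maple, and birch at 15.6% above elm at 12.3%. At 10.0 h elm holds 16.6% of its reagent free and 30.9 mM as dormant form. Its hourly make, averaged over the run, is 0.247 mM h⁻¹, about half of 0.506 mM h⁻¹. Maple averages 0.0362 mM h⁻¹, and a flask like maple but with 20 mM of substrate averages 0.0365 mM h⁻¹.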